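The synthesis rests on disconnecting the C4–C7' bond and forming it from a C9–O–C7' benzyl ether. The feature exploited is that, in the oxolane (ring A), the benzyl carbon C7' on the quaternary carbinol C4 is cis to the hydroxymethyl carbon C9 on C3, so an oxygen bridge from C9 to C7' closes a cis-fused second oxolane (ring B). Irradiation of a (2S,3R)-2-(3,4-dimethoxyphenyl)-oxolan-4-one whose C9 oxygen carries a 3-methoxy-4-tosyloxybenzyl group forms in one operation the C4–C7' bond, ring B and the C4 stereocentre. Reductive cleavage of the C7'–O bond through a quinone methide and acetylation of the tertiary hydroxyl complete the synthesis.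

Key step: step 8

Remarks on the chemistry (assumptions):
- Atom labels used for all locants and descriptors: ring A = O1, C2 (bears the 3,4-dimethoxyphenyl group), C3, C4, C5; C9 = CH2 carbon on C3; C7' = benzylic carbon of the guaiacyl unit; ring B = C4, C3, C9, O, C7'. With these labels the target is (2S,3R,4S).
- The phenol is carried as its 4-methylbenzenesulfonate (tosylate) instead of an acetate. An aryl acetate would be transferred to the alkoxide in the etherification and could undergo photo-Fries rearrangement. The sulfonate withstands alkoxide, acid and light above 300 nm and is removed in the flask of the ring-opening step.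
- C7' of 14 is expected as a mixture of epimers (aryl on the convex face predominating). Both are carried on, since C7' becomes CH2 in step 9, and C7' is left undefined in the SMILES.
- Compounds 1, 2, 5 and 8 are taken as commercial. Compounds 3 and 4 are racemic; for 4 one enantiomer is drawn.

Step 1
Reactants: 1 methyl glycolate; 2 methyl (E)-3-(3,4-dimethoxyphenyl)prop-2-enoate
Product: 4 methyl (2S*,3R*)-2-(3,4-dimethoxyphenyl)-4-oxooxolane-3-carboxylate (racemic trans keto ester), via oxa-Michael adduct 3 (not isolated)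
Conditions: NaH, Et2O, rt; then 2, DMSO, 0 °C to rt; aq HCl
Reagents that add atoms: none
Why: Tandem oxa-Michael addition/Dieckmann condensation, in which the sodium alkoxide of 1 adds to the cinnamate, the ester enolate so formed closes onto the glycolate ester, the final deprotonation of the β-keto ester drives the sequence, and C3 equilibrates through the enol to place the ester trans to the C2 aryl group (racemate).

Step 2
Reactants: 4 methyl (2S*,3R*)-2-(3,4-dimethoxyphenyl)-4-oxooxolane-3-carboxylate; 5 (2R,3R)-butane-2,3-diol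
Product: 6 methyl (2S,3R)-2-(3,4-dimethoxyphenyl)-4-oxooxolane-3-carboxylate (2R,3R)-butane-2,3-diyl ketal (spiro (4R,5R)-4,5-dimethyl-1,3-dioxolane at C4), single diastereomer
Conditions: TsOH·H2O (cat.), benzene, reflux with azeotropic removal of water; then chromatography (or crystallisation) to separate the two diastereomeric ketals
Reagents that add atoms: none
Why: Acid-catalysed ketalisation with a twofold-symmetric diol creates no stereocentre at the spiro carbon, so the two enantiomers of 4 should give only two trans ketals that differ as diastereomers and are separated as such (classical resolution through a covalent chiral derivative), the (2S,3R) isomer being kept and its configuration to be confirmed by X-ray analysis.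

Step 3
Reactants: 6 ketal ester
Product: 7 [(2S,3R)-2-(3,4-dimethoxyphenyl)-4-oxooxolan-3-yl]methanol (2R,3R)-butane-2,3-diyl ketal
Conditions: LiAlH4, THF, 0 °C; aq NaOH work-up
Reagents that add atoms: none
Why: Hydride reduction of the ester with LiAlH4 leaves the ketal and both stereocentres untouched and releases the C9 hydroxyl.

Step 4
Reactants: 8 4-(hydroxymethyl)-2-methoxyphenol (vanillyl alcohol)
Product: 9 4-(hydroxymethyl)-2-methoxyphenyl 4-methylbenzenesulfonate
Conditions: TsCl, K2CO3, acetone, rt
Reagents that add atoms: 4-methylbenzenesulfonyl chloride, Cc1ccc(cc1)S(Cl)(=O)=O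
Why: Chemoselective sulfonylation of the phenoxide, which forms under carbonate while the far less acidic benzylic alcohol stays protonated.

Step 5
Reactants: 9 4-(hydroxymethyl)-2-methoxyphenyl 4-methylbenzenesulfonate
Product: 10 4-(bromomethyl)-2-methoxyphenyl 4-methylbenzenesulfonate
Conditions: PBr3, CH2Cl2, 0 °C
Reagents that add atoms: phosphorus tribromide, BrP(Br)Br
Why: Bromination of a primary benzylic alcohol through its phosphite ester (SN2), giving a bromide that the electron-withdrawing sulfonyloxy group should keep from self-condensing.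

Step 6
Reactants: 7 ketal alcohol; 10 4-(bromomethyl)-2-methoxyphenyl 4-methylbenzenesulfonate
Product: 11 (2S,3R)-2-(3,4-dimethoxyphenyl)-3-{[(3-methoxy-4-tosyloxyphenyl)methoxy]methyl}oxolan-4-one (2R,3R)-butane-2,3-diyl ketal
Conditions: NaH, Bu4NI (cat.), THF/DMF, 0 °C to rt
Reagents that add atoms: none
Why: Williamson etherification of the primary sodium alkoxide with a reactive benzylic bromide builds the C9–O–C7' tether, SN2 displacement being much faster than attack of the alkoxide on the sulfonate sulfur.

Step 7
Reactants: 11 ketal ether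
Product: 12 (2S,3R)-2-(3,4-dimethoxyphenyl)-3-{[(3-methoxy-4-tosyloxyphenyl)methoxy]methyl}oxolan-4-one
Conditions: 2 M aq HCl, THF, 40 °C
Reagents that add atoms: water, O
Why: Acid-catalysed ketal hydrolysis, in which the sulfonyloxy group keeps the tether benzyl ether as acid-stable as an unsubstituted one and C3, now α to the ketone, stays in the more stable trans arrangement to the C2 aryl group.

Step 8
Reactants: 12 (2S,3R)-2-(3,4-dimethoxyphenyl)-3-{[(3-methoxy-4-tosyloxyphenyl)methoxy]methyl}oxolan-4-one
Product: 14 (2S,3R,4S)-bridgehead-hydroxy furofuran (cis-fused rings A and B; OH on C4; 3,4-dimethoxyphenyl on C2; 3-methoxy-4-tosyloxyphenyl on C7'; C7' epimers), via 1,5-biradical 13 (not isolated)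
Conditions: hν (medium-pressure Hg lamp, Pyrex filter, λ > 300 nm), degassed benzene, 0.01 M, 20 °C
Reagents that add atoms: none
Why: Excitation of the n→π* band of the C4 ketone is followed by transfer of a C7' hydrogen to the carbonyl oxygen through a seven-membered transition state (1,6-hydrogen transfer), and the C4 ketyl/C7' benzyl 1,5-biradical 13 then couples to form the C4–C7' bond. The closest known reaction type is the Norrish–Yang photocyclisation with δ-hydrogen abstraction, established for β-alkoxy ketones and for 3-(benzyloxymethyl)oxolan-4-ones, which give bridgehead-hydroxy furofurans. Ring B (C4, C3, C9, O, C7') closes by radical–radical combination of the 1,5-biradical, a five-membered ring annulated onto ring A across C3–C4. The two-atom C9–O link can reach only the C4 face on which C9 stands, so the fusion is cis and C4 is formed with C7' cis to C9 and the hydroxyl trans to it (4S), under control of the C3 stereocentre; C7' is formed without control, which is harmless because it becomes CH2 in step 9. The step needs site selectivity for the C7' hydrogens and for cyclisation over α-cleavage: the γ position of the side chain is oxygen, the hydrogen on C2 is held in ring A out of reach of the carbonyl oxygen, and the C7'–H bonds are benzylic and α to oxygen, which secures δ-abstraction. Light above 300 nm is absorbed by the ketone only, and the aryl sulfonate, unlike an aryl carboxylate, offers no photo-Fries pathway at these wavelengths.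

Step 9
Reactants: 14 bridgehead-hydroxy furofuran tosylate
Product: 17 (2S,3R,4S)-2-(3,4-dimethoxyphenyl)-4-[(4-hydroxy-3-methoxyphenyl)methyl]-3-(hydroxymethyl)oxolan-4-ol, via free phenol 15 (not isolated), via quinone methide 16 (not isolated)
Conditions: NaOH, NaBH4 (excess, in portions), dioxane/H2O, 95 °C; aq HCl to pH 6
Reagents that add atoms: none
Why: Hot hydroxide cleaves the aryl sulfonate at sulfur, the phenoxide expels the C9 alkoxide to open ring B to a para-quinone methide that only the phenolic ring can form, and borohydride adds hydride to C7' (alkaline borohydride reduction of a 4-hydroxybenzyl ether through its quinone methide), so that only the C7'–O bond is cut and C2, C3 and C4 are untouched.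

Step 10
Reactants: 17 triol
Product: 18 (2S,3R,4S)-4-{[4-(tert-butyldimethylsilyloxy)-3-methoxyphenyl]methyl}-3-[(tert-butyldimethylsilyloxy)methyl]-2-(3,4-dimethoxyphenyl)oxolan-4-ol
Conditions: TBSCl, imidazole, DMF, rt
Reagents that add atoms: tert-butyldimethylsilyl chloride, CC(C)(C)[Si](C)(C)Cl
Why: Silylation with TBSCl/imidazole takes the phenol and the primary alcohol but not the hindered tertiary alcohol at C4.

Step 11
Reactants: 18 bis-silyl ether
Product: 19 (2S,3R,4S)-4-acetoxy-4-{[4-(tert-butyldimethylsilyloxy)-3-methoxyphenyl]methyl}-3-[(tert-butyldimethylsilyloxy)methyl]-2-(3,4-dimethoxyphenyl)oxolane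
Conditions: Ac2O, DMAP, Et3N, CH2Cl2, rt to 40 °C
Reagents that add atoms: acetic anhydride, CC(=O)OC(C)=O
Why: DMAP-catalysed acylation through the N-acetylpyridinium ion esterifies the only free hydroxyl, the tertiary one at C4, with retention because the C–O bond is not broken.

Step 12
Reactants: 19 bis-silyl ether acetate
Product: 20 (2S,3R,4S)-4-acetoxy-2-(3,4-dimethoxyphenyl)-4-[(4-hydroxy-3-methoxyphenyl)methyl]-3-(hydroxymethyl)oxolane, equal to [(3S,4R,5S)-5-(3,4-dimethoxyphenyl)-3-[(4-hydroxy-3-methoxyphenyl)methyl]-4-(hydroxymethyl)oxolan-3-yl] acetate (target)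
Conditions: HF·pyridine, pyridine, THF, 0 °C to rt
Reagents that add atoms: none
Why: Fluoride cleavage of the aryl and primary silyl ethers under weakly acidic conditions, in which no alkoxide arises at C9 and the C4 acetate therefore should not migrate to the neighbouring primary hydroxyl.

Compound list
1 | methyl glycolate | COC(=O)CO | starting material
2 | methyl (E)-3-(3,4-dimethoxyphenyl)prop-2-enoate | COC(=O)/C=C/c1ccc(OC)c(OC)c1 | starting material
3 | methyl 3-(3,4-dimethoxyphenyl)-3-(2-methoxy-2-oxoethoxy)propanoate (racemic oxa-Michael adduct, present as its sodium ester enolate) | COC(=O)COC(CC(=O)OC)c1ccc(OC)c(OC)c1 | intermediate (not isolated)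
4 | methyl (2S*,3R*)-2-(3,4-dimethoxyphenyl)-4-oxooxolane-3-carboxylate (racemate, (2S,3R) enantiomer drawn) | O=C1CO[C@H](c2ccc(OC)c(OC)c2)[C@H]1C(=O)OC | intermediate
5 | (2R,3R)-butane-2,3-diol | C[C@@H](O)[C@@H](C)O | starting material
6 | methyl (2S,3R)-2-(3,4-dimethoxyphenyl)-4-oxooxolane-3-carboxylate (2R,3R)-butane-2,3-diyl ketal | C[C@H]1OC2(CO[C@H](c3ccc(OC)c(OC)c3)[C@H]2C(=O)OC)O[C@@H]1C | intermediate
7 | [(2S,3R)-2-(3,4-dimethoxyphenyl)-4-oxooxolan-3-yl]methanol (2R,3R)-butane-2,3-diyl ketal | C[C@H]1OC2(CO[C@H](c3ccc(OC)c(OC)c3)[C@H]2CO)O[C@@H]1C | intermediate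
8 | 4-(hydroxymethyl)-2-methoxyphenol (vanillyl alcohol) | COc1cc(CO)ccc1O | starting material
9 | 4-(hydroxymethyl)-2-methoxyphenyl 4-methylbenzenesulfonate | COc1cc(CO)ccc1OS(=O)(=O)c1ccc(C)cc1 | intermediate
10 | 4-(bromomethyl)-2-methoxyphenyl 4-methylbenzenesulfonate | COc1cc(CBr)ccc1OS(=O)(=O)c1ccc(C)cc1 | intermediate
11 | (2S,3R)-2-(3,4-dimethoxyphenyl)-3-{[(3-methoxy-4-tosyloxyphenyl)methoxy]methyl}oxolan-4-one (2R,3R)-butane-2,3-diyl ketal | C[C@H]1OC2(CO[C@H](c3ccc(OC)c(OC)c3)[C@H]2COCc2ccc(OS(=O)(=O)c3ccc(C)cc3)c(OC)c2)O[C@@H]1C | intermediate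
12 | (2S,3R)-2-(3,4-dimethoxyphenyl)-3-{[(3-methoxy-4-tosyloxyphenyl)methoxy]methyl}oxolan-4-one | O=C1CO[C@H](c2ccc(OC)c(OC)c2)[C@H]1COCc1ccc(OS(=O)(=O)c2ccc(C)cc2)c(OC)c1 | intermediate (key-step precursor)
13 | 1,5-biradical of 12 (C4 hydroxy-substituted radical, C7' benzylic radical) | O[C]1CO[C@H](c2ccc(OC)c(OC)c2)[C@H]1CO[CH]c1ccc(OS(=O)(=O)c2ccc(C)cc2)c(OC)c1 | intermediate (not isolated)
14 | (2S,3R,4S)-bridgehead-hydroxy furofuran, 3-methoxy-4-tosyloxyphenyl on C7' (C7' epimers) | Cc1ccc(cc1)S(=O)(=O)Oc1ccc(cc1OC)C1OC[C@@H]2[C@@H](c3ccc(OC)c(OC)c3)OC[C@]12O | intermediate (key-step product)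
15 | free phenol of 14 (present as sodium phenoxide) | COc1cc(ccc1O)C1OC[C@@H]2[C@@H](c3ccc(OC)c(OC)c3)OC[C@]12O | intermediate (not isolated)
16 | para-quinone methide: 2-(3,4-dimethoxyphenyl)-3-(hydroxymethyl)-4-[(3-methoxy-4-oxocyclohexa-2,5-dien-1-ylidene)methyl]oxolan-4-ol, configured at C2, C3, C4 as in 17 | COC1=CC(=C[C@@]2(O)CO[C@H](c3ccc(OC)c(OC)c3)[C@H]2CO)C=CC1=O | intermediate (not isolated)
17 | (2S,3R,4S)-2-(3,4-dimethoxyphenyl)-4-[(4-hydroxy-3-methoxyphenyl)methyl]-3-(hydroxymethyl)oxolan-4-ol | COc1cc(C[C@@]2(O)CO[C@H](c3ccc(OC)c(OC)c3)[C@H]2CO)ccc1O | intermediate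
18 | bis(tert-butyldimethylsilyl) ether of 17 (phenol and C9 hydroxyl silylated, C4 hydroxyl free) | COc1cc(C[C@@]2(O)CO[C@H](c3ccc(OC)c(OC)c3)[C@H]2CO[Si](C)(C)C(C)(C)C)ccc1O[Si](C)(C)C(C)(C)C | intermediate
19 | C4 acetate of 18 | COc1cc(C[C@@]2(OC(C)=O)CO[C@H](c3ccc(OC)c(OC)c3)[C@H]2CO[Si](C)(C)C(C)(C)C)ccc1O[Si](C)(C)C(C)(C)C | intermediate
20 | [(3S,4R,5S)-5-(3,4-dimethoxyphenyl)-3-[(4-hydroxy-3-methoxyphenyl)methyl]-4-(hydroxymethyl)oxolan-3-yl] acetate | COc1cc(C[C@@]2(OC(C)=O)CO[C@H](c3ccc(OC)c(OC)c3)[C@H]2CO)ccc1O | target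

Total step count: 12. Longest linear sequence: 10 steps (steps 1, 2, 3, 6, 7, 8, 9, 10, 11, 12); steps 4 and 5 prepare bromide 10.

Steps most likely to fail

Step 8 (key step). The excited ketone may undergo α-cleavage (ring opening, decarbonylation), or the biradical may return its hydrogen faster than it closes, so that little furofuran accumulates. The fallback sets out from 7 and comes back at 20; it builds the C4 carbinol by sterically controlled epoxidation and forms the C7'–aryl bond instead of the C4–C7' bond. Alcohol 7 is silylated (TBDPSCl, imidazole, DMF) to the tert-butyldiphenylsilyl ether F1, and aqueous HCl in THF removes the ketal to give the ketone F2. Wittig methylenation (Ph3P=CH2 from Ph3PCH3Br and KOtBu, THF, 0 °C) gives the 4-methylene oxolane F3. mCPBA (NaHCO3, CH2Cl2, 0 °C) should attack the exocyclic alkene anti to the C3 substituent and give the spiro-epoxide F4 with its oxygen trans to C9. Commercial 4-bromo-2-methoxyphenol is silylated to the aryl bromide F5, converted to its Grignard reagent (Mg, THF) and added to F4 with CuI (cat.) at the epoxide CH2, giving the tertiary alcohol F6 with the benzyl group cis to C9. Acetylation (Ac2O, DMAP, Et3N) gives the tertiary acetate F7, and TBAF buffered with AcOH removes both silyl groups to give 20.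

Step 9. Expulsion of the C9 alkoxide from the phenoxide may be slow, so that ring B recloses faster than hydride is delivered, or the β-hydroxy quinone methide may rearrange before it is reduced. The fallback sets out from 14 and comes back at 17; it replaces the ionic reduction by catalytic hydrogenolysis. The sulfonate is cleaved alone (NaOH, MeOH/H2O, reflux) and phenol 15 is isolated. Hydrogenolysis (H2, 1 atm, Pd/C, MeOH, rt, stopped after one equivalent) should cleave the benzylic C7'–O bond para to the free phenol ahead of the C2–O1 bond of the non-phenolic ring, giving 17. This fallback makes no compound beyond the list (none F0).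

Step 2. The two diastereomeric ketals may not be discriminated well enough on silica or on crystallisation, so that stereochemically pure material is not obtained; the dimethyl-substituted ketal is also the slower one to hydrolyse in step 7. The fallback sets out from 4 and comes back at 12; it resolves enantiomers on a chiral stationary phase instead of through covalent diastereomers. Ketalisation of 4 with ethylene glycol (TsOH·H2O, benzene, reflux) gives the racemic ethylene ketal ester F8, and LiAlH4 gives the racemic ethylene ketal alcohol F9. Preparative supercritical-fluid chromatography on an amylose tris(3,5-dimethylphenylcarbamate) phase gives the (2S,3R) ethylene ketal alcohol F10. Etherification with 10 (NaH, Bu4NI, THF/DMF) gives the ethylene ketal ether F11, and aqueous HCl in THF gives 12.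

Further compounds
F1 | step 8 | tert-butyldiphenylsilyl ether of 7 | C[C@H]1OC2(CO[C@H](c3ccc(OC)c(OC)c3)[C@H]2CO[Si](c2ccccc2)(c2ccccc2)C(C)(C)C)O[C@@H]1C
F2 | step 8 | (2S,3R)-3-[(tert-butyldiphenylsilyloxy)methyl]-2-(3,4-dimethoxyphenyl)oxolan-4-one | O=C1CO[C@H](c2ccc(OC)c(OC)c2)[C@H]1CO[Si](c1ccccc1)(c1ccccc1)C(C)(C)C
F3 | step 8 | (2S,3R)-3-[(tert-butyldiphenylsilyloxy)methyl]-2-(3,4-dimethoxyphenyl)-4-methylideneoxolane | C=C1CO[C@H](c2ccc(OC)c(OC)c2)[C@H]1CO[Si](c1ccccc1)(c1ccccc1)C(C)(C)C
F4 | step 8 | spiro-epoxide of F3 at C4, epoxide oxygen trans to C9 | C1[C@@]2(O1)CO[C@H](c3ccc(OC)c(OC)c3)[C@H]2CO[Si](c2ccccc2)(c2ccccc2)C(C)(C)C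
F5 | step 8 | (4-bromo-2-methoxyphenoxy)(tert-butyl)dimethylsilane | COc1cc(Br)ccc1O[Si](C)(C)C(C)(C)C
F6 | step 8 | (2S,3R,4S)-4-{[4-(tert-butyldimethylsilyloxy)-3-methoxyphenyl]methyl}-3-[(tert-butyldiphenylsilyloxy)methyl]-2-(3,4-dimethoxyphenyl)oxolan-4-ol | COc1cc(C[C@@]2(O)CO[C@H](c3ccc(OC)c(OC)c3)[C@H]2CO[Si](c2ccccc2)(c2ccccc2)C(C)(C)C)ccc1O[Si](C)(C)C(C)(C)C
F7 | step 8 | C4 acetate of F6 | COc1cc(C[C@@]2(OC(C)=O)CO[C@H](c3ccc(OC)c(OC)c3)[C@H]2CO[Si](c2ccccc2)(c2ccccc2)C(C)(C)C)ccc1O[Si](C)(C)C(C)(C)C
F0 | step 9 | none | none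
F8 | step 2 | methyl (2S*,3R*)-2-(3,4-dimethoxyphenyl)-4-oxooxolane-3-carboxylate ethane-1,2-diyl ketal (racemate, one enantiomer drawn) | C1COC2(O1)CO[C@H](c3ccc(OC)c(OC)c3)[C@H]2C(=O)OC
F9 | step 2 | [(2S*,3R*)-2-(3,4-dimethoxyphenyl)-4-oxooxolan-3-yl]methanol ethane-1,2-diyl ketal (racemate, one enantiomer drawn) | C1COC2(O1)CO[C@H](c3ccc(OC)c(OC)c3)[C@H]2CO
F10 | step 2 | [(2S,3R)-2-(3,4-dimethoxyphenyl)-4-oxooxolan-3-yl]methanol ethane-1,2-diyl ketal (single enantiomer) | C1COC2(O1)CO[C@H](c3ccc(OC)c(OC)c3)[C@H]2CO
F11 | step 2 | (2S,3R)-2-(3,4-dimethoxyphenyl)-3-{[(3-methoxy-4-tosyloxyphenyl)methoxy]methyl}oxolan-4-one ethane-1,2-diyl ketal | C1COC2(O1)CO[C@H](c3ccc(OC)c(OC)c3)[C@H]2COCc2ccc(OS(=O)(=O)c3ccc(C)cc3)c(OC)c2
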